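**Plan**

- Retrosynthesis (carotenoid numbering; triol half unprimed, acetylenic half primed): cut C14'–C15' (the key sp2–sp2 bond), then C14–C15. The two carbons between the cuts are an (E)-vinylene linchpin. The two C18 halves that remain are the same ring-dienediyne, cut further at C11=C12 (olefination) and C6–C7 (alkynylation of a ring enol triflate).
- Feature that allows the key event: next to the key bond, C13' carries methyl C20' on an E trisubstituted alkene and C14' is a CH. This is the retron of a syn-methylmetalation of a terminal C13'≡C14' alkyne. The other triple bond C7'≡C8' is internal and shielded by ring carbon C6' (tetrasubstituted C5'=C6', gem-dimethyl C1') and by C9', so it stays out of the carbometalation.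
- Forward: actinol ring → enol triflate → C6–C7 Sonogashira → C11=C12 olefination → common alkyne. One part becomes the triol ring (directed epoxidation, hydrolysis), is silylated and extended by methyl C20 and the C15/C15' vinylene to a bromide. The other part is methylmetalated and coupled with that bromide, then desilylation, and last a hydroxyl-directed reduction of C7≡C8 to the 7E alkene.
- Stereochemistry: C3 and C3' come from (4R,6R)-actinol; C5 and C6 from O-3-directed syn-epoxidation and trans-diaxial hydrolysis with inversion at C5. 9E/9'E come from the enynol, 11E/11'E from the olefination, 13E/13'E from syn-carboalumination, 15E from (E)-1-bromo-2-iodoethene, 7E from trans-hydroalumination.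

Key step: step 13

Assumption: (4R,6R)-actinol (compound 1) is taken as a purchasable chiral ketone; the other starting materials are common catalogue chemicals.

**Route**

Step 1
Reactants: 1 (4R,6R)-actinol
Product: 2 (4R,6R)-4-[(tert-butyldimethylsilyl)oxy]-2,2,6-trimethylcyclohexan-1-one
Conditions: TBSCl, imidazole, DMF, rt
Reagents that add atoms: tert-butyldimethylsilyl chloride, CC(C)(C)[Si](C)(C)Cl
Why: Standard imidazole-mediated silylation of the secondary alcohol masks O-3 for the enolate step and touches neither the ketone nor a stereocentre.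

Step 2
Reactants: 2 silyloxy ketone
Product: 4 (4R)-4-[(tert-butyldimethylsilyl)oxy]-2,6,6-trimethylcyclohex-1-en-1-yl trifluoromethanesulfonate, via lithium enolate 3 (not isolated)
Conditions: LiN(iPr)2, THF, −78 → 0 °C; then PhNTf2, 0 °C → rt
Reagents that add atoms: N-phenylbis(trifluoromethanesulfonimide), O=S(=O)(N(c1ccccc1)S(=O)(=O)C(F)(F)F)C(F)(F)F
Why: The ketone can enolise only towards C6 (C2 is quaternary), so deprotonation and O-sulfonylation should give a single tetrasubstituted enol triflate; the C6 stereocentre is erased on purpose and C4 is untouched.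

Step 3
Reactants: 4 enol triflate; 5 (2E)-3-methylpent-2-en-4-yn-1-ol
Product: 6 (2E)-5-[(4R)-4-[(tert-butyldimethylsilyl)oxy]-2,6,6-trimethylcyclohex-1-en-1-yl]-3-methylpent-2-en-4-yn-1-ol
Conditions: Pd(PPh3)2Cl2 (5 mol%), CuI (10 mol%), Et3N, DMF, 50 °C
Reagents that add atoms: none
Why: Sonogashira coupling of an alkenyl triflate with a terminal alkyne forms the C6–C7 bond and carries the 9E geometry of the enynol through unchanged; the free primary alcohol and the silyl ether are tolerated.

Step 4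
Reactants: 6 enynol
Product: 7 (2E)-5-[(4R)-4-[(tert-butyldimethylsilyl)oxy]-2,6,6-trimethylcyclohex-1-en-1-yl]-3-methylpent-2-en-4-ynal
Conditions: activated MnO2 (excess), CH2Cl2, rt, dark
Reagents that add atoms: none
Why: Chemoselective MnO2 oxidation of the primary allylic alcohol should give the conjugated aldehyde without change of the 9E double bond.

Step 5
Reactants: 8 3-bromo-1-(trimethylsilyl)prop-1-yne; 9 triethyl phosphite
Product: 10 diethyl [3-(trimethylsilyl)prop-2-yn-1-yl]phosphonate
Conditions: neat, 110 °C, bromoethane distilled off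
Reagents that add atoms: none
Why: Michaelis–Arbuzov reaction of a reactive propargylic bromide with a trialkyl phosphite.

Step 6
Reactants: 7 ynenal; 10 propargylic phosphonate
Product: 12 tert-butyldimethyl{[(1R)-3,5,5-trimethyl-4-[(3E,5E)-3-methyl-8-(trimethylsilyl)octa-3,5-dien-1,7-diyn-1-yl]cyclohex-3-en-1-yl]oxy}silane, via lithiated phosphonate 11 (not isolated)
Conditions: 10, LiN(SiMe3)2, THF, −78 °C; then 7, −78 → 0 °C
Reagents that add atoms: none
Why: Horner–Wadsworth–Emmons olefination with a stabilised propargylic phosphonate anion forms C11=C12 with the E isomer favoured; a minor Z isomer would be removed by chromatography.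

Step 7
Reactants: 12 bis-silylated ring-dienediyne
Product: 13 (1R)-3,5,5-trimethyl-4-[(3E,5E)-3-methylocta-3,5-dien-1,7-diyn-1-yl]cyclohex-3-en-1-ol
Conditions: Bu4NF (2.5 equiv), THF, 0 °C → rt
Reagents that add atoms: none
Why: Fluoride cleaves the O–Si and the alkynyl C–Si bond in one operation and gives the hydroxy terminal alkyne that serves as the acetylenic half as such and as the precursor of the triol half.

Step 8
Reactants: 13 hydroxy ring-dienediyne
Product: 14 (1S,3S,6S)-1,5,5-trimethyl-6-[(3E,5E)-3-methylocta-3,5-dien-1,7-diyn-1-yl]-7-oxabicyclo[4.1.0]heptan-3-ol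
Conditions: VO(acac)2 (5 mol%), tBuOOH (1.5 equiv, decane), CH2Cl2, 0 °C → rt
Reagents that add atoms: tert-butyl hydroperoxide, CC(C)(C)OO
Why: Vanadium-catalysed hydroxyl-directed epoxidation of a cyclic homoallylic alcohol, in which the C3 alkoxide bound to the vanadium peroxide delivers oxygen to the face of C5=C6 that it occupies (sets C5 and C6 with the oxirane cis to O-3); the remote alkenes and both alkynes have no directing group and should stay untouched.

Step 9
Reactants: 14 syn-epoxide
Product: 15 (1S,2R,4S)-1-[(3E,5E)-3-methylocta-3,5-dien-1,7-diyn-1-yl]-2,6,6-trimethylcyclohexane-1,2,4-triol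
Conditions: HClO4 (0.1 equiv), THF–H2O 3:1, 0 °C → rt; NaHCO3 quench
Reagents that add atoms: water, O
Why: Acid-catalysed trans-diaxial (Fürst–Plattner) epoxide hydrolysis, in which water attacks the tertiary alkyl terminus C5 from the face opposite the oxirane because positive charge at C6 is destabilised by the sp carbon C7; C5 is inverted, the C6–O bond is kept, and the 5,6-trans-diol results with O-5 trans and O-6 cis to O-3.

Step 10
Reactants: 15 triol
Product: 16 (1S,2R,4S)-1-[(3E,5E)-3-methylocta-3,5-dien-1,7-diyn-1-yl]-2,6,6-trimethyl-1,2,4-tris[(triethylsilyl)oxy]cyclohexane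
Conditions: Et3SiOTf (5 equiv), 2,6-lutidine (8 equiv), CH2Cl2, −78 °C → rt
Reagents that add atoms: triethylsilyl trifluoromethanesulfonate, CC[Si](CC)(CC)OS(=O)(=O)C(F)(F)F
Why: Silyl triflate silylation covers the secondary and both hindered tertiary hydroxyls so that the organoaluminium and organozinc steps meet no O–H, and the terminal alkyne C–H is not silylated under these non-metallating conditions.

Step 11
Reactants: 17 acetylene
Product: 18 (E)-1-bromo-2-iodoethene
Conditions: IBr, 48% aq. HBr, 0 °C, C2H2 (1 atm)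
Reagents that add atoms: iodine monobromide, BrI
Why: Electrophilic anti addition of I–Br across acetylene through an iodonium ion should give the E dihalide, whose C–I and C–Br bonds can be addressed one after the other.

Step 12
Reactants: 16 tris-silylated triol alkyne; 18 (E)-1-bromo-2-iodoethene
Product: 20 (1S,2R,4S)-1-[(3E,5E,7E,9E)-10-bromo-3,7-dimethyldeca-3,5,7,9-tetraen-1-yn-1-yl]-2,6,6-trimethyl-1,2,4-tris[(triethylsilyl)oxy]cyclohexane, via alkenyldimethylalane 19 (not isolated)
Conditions: (i) AlMe3 (2.5 equiv), (C5H5)2ZrCl2 (1 equiv), ClCH2CH2Cl, 0 → 23 °C; (ii) evaporate, THF; 18 (1.5 equiv), ZnCl2 (1 equiv), Pd2(dba)3 (2.5 mol%), P(2-furyl)3 (10 mol%), 23 °C, dark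
Reagents that add atoms: trimethylaluminium, C[Al](C)C
Why: Zirconium-catalysed syn-methylalumination of the terminal C13≡C14 alkyne (methyl C20 to C13, Al to C14, hence 13E) followed by Negishi-type palladium/zinc-catalysed coupling at the more reactive C–I bond of 18 forms C14–C15 with retention at both alkenyl carbons and leaves the C15'–Br bond for the next step.

Step 13
Reactants: 13 hydroxy ring-dienediyne; 20 polyenyl bromide
Product: 22 3,5,6-tris-O-(triethylsilyl)-(3S,5R,6S,3'R)-7,8,7',8'-tetradehydro-5,6-dihydro-β,β-carotene-3,5,6,3'-tetrol, via alkenylalane 21 (not isolated)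
Conditions: (i) 13 (1.2 equiv), AlMe3 (3.5 equiv), (C5H5)2ZrCl2 (1 equiv), ClCH2CH2Cl, 0 → 23 °C; (ii) evaporate, THF; 20 (1.0 equiv), ZnCl2 (1 equiv), Pd2(dba)3 (2.5 mol%), P(2-furyl)3 (10 mol%), THF–DMF, 23 °C, dark; aq. NaHCO3 work-up
Reagents that add atoms: trimethylaluminium, C[Al](C)C
Why: (C5H5)2ZrCl2 and AlMe3 form a methylzirconocene–aluminium species that adds methyl and metal syn across the terminal C13'≡C14' bond through a four-centre transition state, methyl to the internal C13' (it becomes C20') and metal to C14', after the first equivalent of AlMe3 has masked the C3' hydroxyl as O–AlMe2; the alkenylalane 21 is then passed through zinc to palladium, which in its zerovalent state has inserted into the C15'–Br bond of 20 with retention, and reductive elimination forms the C14'–C15' bond. The closest known reaction type is the Negishi tandem zirconium-catalysed carboalumination and palladium/zinc-catalysed alkenyl–alkenyl coupling, which is established for junctions of this kind in conjugated polyenes and for alkynes that carry a free hydroxyl. No ring is closed and no stereocentre is formed; the new stereo-element is the 13'E trisubstituted double bond, fixed by the syn addition and by retention at both carbons in the coupling, while 15E is carried in unchanged from the bromide. The step needs regioselectivity (Al on the terminal carbon), secured by the terminal alkyne; chemoselectivity for C13'≡C14' over C7'≡C8', secured because the latter is internal and flanked by the fully substituted ring carbon C6' and the methyl-bearing C9'; and inertness of C7≡C8 in 20, which is internal, sits next to the quaternary silyloxy carbon C6 and is met only after the excess AlMe3 has been removed.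

Step 14
Reactants: 22 tris-silylated C40 compound
Product: 23 (3S,5R,6S,3'R)-7,8,7',8'-tetradehydro-5,6-dihydro-β,β-carotene-3,5,6,3'-tetrol
Conditions: Bu4NF (5 equiv), THF, 0 °C → rt, dark
Reagents that add atoms: none
Why: Fluoride-mediated cleavage of the three triethylsilyl ethers under non-acidic conditions should spare the polyene and the tertiary propargylic carbinol.

Step 15
Reactants: 23 tetradehydro tetrol
Product: 25 heteroxanthin (3S,5R,6R,3'R)-7',8'-didehydro-5,6-dihydro-β,β-carotene-3,5,6,3'-tetrol, via cyclic alkenylaluminate 24 (not isolated)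
Conditions: NaAlH2(OCH2CH2OMe)2 (8 equiv), THF, 0 °C → rt, dark; then aq. KNaC4H4O6
Reagents that add atoms: none
Why: Hydroxyl-directed trans-hydroalumination of a propargylic alcohol, in which the C6 alkoxyaluminium hydride delivers hydride to C7 and closes a five-membered oxaluminate on C8 whose protonolysis gives the 7E alkene; only the triple bond with a neighbouring hydroxyl reacts, so C7'≡C8' should persist.

**Compound list**

1 | (4R,6R)-4-hydroxy-2,2,6-trimethylcyclohexan-1-one ((4R,6R)-actinol) | C[C@H]1C(=O)C(C)(C)C[C@H](O)C1 | starting material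
2 | (4R,6R)-4-[(tert-butyldimethylsilyl)oxy]-2,2,6-trimethylcyclohexan-1-one | C[C@H]1C(=O)C(C)(C)C[C@H](O[Si](C)(C)C(C)(C)C)C1 | intermediate
3 | lithium (4R)-4-[(tert-butyldimethylsilyl)oxy]-2,6,6-trimethylcyclohex-1-en-1-olate | CC1=C([O-])C(C)(C)C[C@H](O[Si](C)(C)C(C)(C)C)C1.[Li+] | intermediate
4 | (4R)-4-[(tert-butyldimethylsilyl)oxy]-2,6,6-trimethylcyclohex-1-en-1-yl trifluoromethanesulfonate | CC1=C(OS(=O)(=O)C(F)(F)F)C(C)(C)C[C@H](O[Si](C)(C)C(C)(C)C)C1 | intermediate
5 | (2E)-3-methylpent-2-en-4-yn-1-ol | C#C/C(C)=C/CO | starting material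
6 | (2E)-5-[(4R)-4-[(tert-butyldimethylsilyl)oxy]-2,6,6-trimethylcyclohex-1-en-1-yl]-3-methylpent-2-en-4-yn-1-ol | CC1=C(C#C/C(C)=C/CO)C(C)(C)C[C@H](O[Si](C)(C)C(C)(C)C)C1 | intermediate
7 | (2E)-5-[(4R)-4-[(tert-butyldimethylsilyl)oxy]-2,6,6-trimethylcyclohex-1-en-1-yl]-3-methylpent-2-en-4-ynal | CC1=C(C#C/C(C)=C/C=O)C(C)(C)C[C@H](O[Si](C)(C)C(C)(C)C)C1 | intermediate
8 | 3-bromo-1-(trimethylsilyl)prop-1-yne | C[Si](C)(C)C#CCBr | starting material
9 | triethyl phosphite | CCOP(OCC)OCC | starting material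
10 | diethyl [3-(trimethylsilyl)prop-2-yn-1-yl]phosphonate | CCOP(=O)(CC#C[Si](C)(C)C)OCC | intermediate
11 | lithium salt of the α-carbanion of 10 | CCOP(=O)([CH-]C#C[Si](C)(C)C)OCC.[Li+] | intermediate
12 | tert-butyldimethyl{[(1R)-3,5,5-trimethyl-4-[(3E,5E)-3-methyl-8-(trimethylsilyl)octa-3,5-dien-1,7-diyn-1-yl]cyclohex-3-en-1-yl]oxy}silane | CC1=C(C#C/C(C)=C/C=C/C#C[Si](C)(C)C)C(C)(C)C[C@H](O[Si](C)(C)C(C)(C)C)C1 | intermediate
13 | (1R)-3,5,5-trimethyl-4-[(3E,5E)-3-methylocta-3,5-dien-1,7-diyn-1-yl]cyclohex-3-en-1-ol | CC1=C(C#C/C(C)=C/C=C/C#C)C(C)(C)C[C@H](O)C1 | intermediate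
14 | (1S,3S,6S)-1,5,5-trimethyl-6-[(3E,5E)-3-methylocta-3,5-dien-1,7-diyn-1-yl]-7-oxabicyclo[4.1.0]heptan-3-ol (oxirane oxygen cis to the hydroxyl) | C[C@@]12O[C@]1(C#C/C(C)=C/C=C/C#C)C(C)(C)C[C@H](O)C2 | intermediate
15 | (1S,2R,4S)-1-[(3E,5E)-3-methylocta-3,5-dien-1,7-diyn-1-yl]-2,6,6-trimethylcyclohexane-1,2,4-triol | C#C/C=C/C=C(C)/C#C[C@@]1(O)C(C)(C)C[C@H](O)C[C@@]1(C)O | intermediate
16 | (1S,2R,4S)-1-[(3E,5E)-3-methylocta-3,5-dien-1,7-diyn-1-yl]-2,6,6-trimethyl-1,2,4-tris[(triethylsilyl)oxy]cyclohexane | C#C/C=C/C=C(C)/C#C[C@@]1(O[Si](CC)(CC)CC)C(C)(C)C[C@H](O[Si](CC)(CC)CC)C[C@@]1(C)O[Si](CC)(CC)CC | intermediate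
17 | acetylene | C#C | starting material
18 | (E)-1-bromo-2-iodoethene | Br/C=C/I | intermediate
19 | (E)-alkenyldimethylalane from syn-methylalumination of 16 (Al on C14, methyl C20 on C13) | C[Al](C)/C=C(C)/C=C/C=C(C)/C#C[C@@]1(O[Si](CC)(CC)CC)C(C)(C)C[C@H](O[Si](CC)(CC)CC)C[C@@]1(C)O[Si](CC)(CC)CC | intermediate
20 | (1S,2R,4S)-1-[(3E,5E,7E,9E)-10-bromo-3,7-dimethyldeca-3,5,7,9-tetraen-1-yn-1-yl]-2,6,6-trimethyl-1,2,4-tris[(triethylsilyl)oxy]cyclohexane | Br/C=C/C=C(C)/C=C/C=C(C)/C#C[C@@]1(O[Si](CC)(CC)CC)C(C)(C)C[C@H](O[Si](CC)(CC)CC)C[C@@]1(C)O[Si](CC)(CC)CC | intermediate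
21 | (E)-alkenyldimethylalane from syn-methylalumination of 13, with O-3' as its dimethylaluminium alkoxide | CC1=C(C#C/C(C)=C/C=C/C(C)=C/[Al](C)C)C(C)(C)C[C@H](O[Al](C)C)C1 | intermediate
22 | 3,5,6-tris-O-(triethylsilyl)-(3S,5R,6S,3'R)-7,8,7',8'-tetradehydro-5,6-dihydro-β,β-carotene-3,5,6,3'-tetrol | CC1=C(C#C/C(C)=C/C=C/C(C)=C/C=C/C=C(C)/C=C/C=C(C)/C#C[C@@]2(O[Si](CC)(CC)CC)C(C)(C)C[C@H](O[Si](CC)(CC)CC)C[C@@]2(C)O[Si](CC)(CC)CC)C(C)(C)C[C@H](O)C1 | intermediate
23 | (3S,5R,6S,3'R)-7,8,7',8'-tetradehydro-5,6-dihydro-β,β-carotene-3,5,6,3'-tetrol | CC1=C(C#C/C(C)=C/C=C/C(C)=C/C=C/C=C(C)/C=C/C=C(C)/C#C[C@@]2(O)C(C)(C)C[C@H](O)C[C@@]2(C)O)C(C)(C)C[C@H](O)C1 | intermediate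
24 | sodium cyclic alkoxy(alkenyl)bis(2-methoxyethoxy)aluminate from 23 (five-membered ring O-6, Al, C8, C7, C6; the other three hydroxyls drawn free) | CC1=C(C#C/C(C)=C/C=C/C(C)=C/C=C/C=C(C)/C=C/C=C(C)/C3=C[C@@]2(O[Al-]3(OCCOC)OCCOC)C(C)(C)C[C@H](O)C[C@@]2(C)O)C(C)(C)C[C@H](O)C1.[Na+] | intermediate
25 | heteroxanthin, (3S,5R,6R,3'R)-7',8'-didehydro-5,6-dihydro-β,β-carotene-3,5,6,3'-tetrol | CC1=C(C#C/C(C)=C/C=C/C(C)=C/C=C/C=C(C)/C=C/C=C(C)/C=C/[C@@]2(O)C(C)(C)C[C@H](O)C[C@@]2(C)O)C(C)(C)C[C@H](O)C1 | target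

**Step count and risks**

Total step count: 15. Longest linear sequence: 13 steps (steps 1, 2, 3, 4, 6, 7, 8, 9, 10, 12, 13, 14, 15).

Steps most likely to fail:

Step 9 (epoxide hydrolysis). The cation-like C5 centre may lose a proton or undergo a 1,2-shift faster than water captures it, or water may open the oxirane at C6. The fallback sets out from 14 and comes back at 15. Perhydrolysis of 14 with anhydrous ethereal H2O2 and catalytic H3PMo12O40 at room temperature lets the much more nucleophilic peroxide capture C5 with inversion under nearly neutral conditions. It should give the trans-hydroxy hydroperoxide (1S,2R,4S)-2-hydroperoxy-1-[(3E,5E)-3-methylocta-3,5-dien-1,7-diyn-1-yl]-2,6,6-trimethylcyclohexane-1,4-diol F1. Reduction of the O–O bond with PPh3 in THF then gives 15.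

Step 8 (directed epoxidation). Oxygen delivery from a homoallylic hydroxyl to the alkyne-conjugated, tetrasubstituted C5=C6 bond may be slow, so that oxidation of the secondary alcohol competes, or the syn-facial selectivity may be poor.

Step 15 (final reduction). Chemoselectivity between the two triple bonds may be lost, or the unprotected C40 polyene may be degraded or isomerised in the basic aluminate medium. The fallback sets out from 15 and comes back at 25, and moves the reduction to the C18 stage.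
- 15 with NaAlH2(OCH2CH2OMe)2 in THF should give (1R,2R,4S)-1-[(1E,3E,5E)-3-methylocta-1,3,5-trien-7-yn-1-yl]-2,6,6-trimethylcyclohexane-1,2,4-triol F2.
- Et3SiOTf and 2,6-lutidine give its tris(triethylsilyl) ether F3.
- Methylalumination with AlMe3 and (C5H5)2ZrCl2 gives the alkenyldimethylalane F4 (not isolated), which is coupled with 18 as in step 12 to the bromide (1R,2R,4S)-1-[(1E,3E,5E,7E,9E)-10-bromo-3,7-dimethyldeca-1,3,5,7,9-pentaen-1-yl]-2,6,6-trimethyl-1,2,4-tris[(triethylsilyl)oxy]cyclohexane F5.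
- Coupling of F5 with alkenylalane 21 as in step 13 gives 3,5,6-tris-O-(triethylsilyl)heteroxanthin F6.
- Bu4NF gives 25.

**Further compounds**

F1 | step 9 | (1S,2R,4S)-2-hydroperoxy-1-[(3E,5E)-3-methylocta-3,5-dien-1,7-diyn-1-yl]-2,6,6-trimethylcyclohexane-1,4-diol | C#C/C=C/C=C(C)/C#C[C@@]1(O)C(C)(C)C[C@H](O)C[C@@]1(C)OO
F2 | step 15 | (1R,2R,4S)-1-[(1E,3E,5E)-3-methylocta-1,3,5-trien-7-yn-1-yl]-2,6,6-trimethylcyclohexane-1,2,4-triol | C#C/C=C/C=C(C)/C=C/[C@@]1(O)C(C)(C)C[C@H](O)C[C@@]1(C)O
F3 | step 15 | (1R,2R,4S)-1-[(1E,3E,5E)-3-methylocta-1,3,5-trien-7-yn-1-yl]-2,6,6-trimethyl-1,2,4-tris[(triethylsilyl)oxy]cyclohexane | C#C/C=C/C=C(C)/C=C/[C@@]1(O[Si](CC)(CC)CC)C(C)(C)C[C@H](O[Si](CC)(CC)CC)C[C@@]1(C)O[Si](CC)(CC)CC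
F4 | step 15 | (E)-alkenyldimethylalane from syn-methylalumination of F3 | C[Al](C)/C=C(C)/C=C/C=C(C)/C=C/[C@@]1(O[Si](CC)(CC)CC)C(C)(C)C[C@H](O[Si](CC)(CC)CC)C[C@@]1(C)O[Si](CC)(CC)CC
F5 | step 15 | (1R,2R,4S)-1-[(1E,3E,5E,7E,9E)-10-bromo-3,7-dimethyldeca-1,3,5,7,9-pentaen-1-yl]-2,6,6-trimethyl-1,2,4-tris[(triethylsilyl)oxy]cyclohexane | Br/C=C/C=C(C)/C=C/C=C(C)/C=C/[C@@]1(O[Si](CC)(CC)CC)C(C)(C)C[C@H](O[Si](CC)(CC)CC)C[C@@]1(C)O[Si](CC)(CC)CC
F6 | step 15 | 3,5,6-tris-O-(triethylsilyl)heteroxanthin | CC1=C(C#C/C(C)=C/C=C/C(C)=C/C=C/C=C(C)/C=C/C=C(C)/C=C/[C@@]2(O[Si](CC)(CC)CC)C(C)(C)C[C@H](O[Si](CC)(CC)CC)C[C@@]2(C)O[Si](CC)(CC)CC)C(C)(C)C[C@H](O)C1
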